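The earlier runs and the new flask are calculated with constants of no real substance; the scatter is artificial.

| flask | starting complex | incoming ligand | remark | time |
|---|---|---|---|---|
| epsilon | 44 mM | 74 mM | run made earlier |  |
| delta | 44 mM | 120 mM | run made earlier |  |
| zeta | 66 mM | 52.8 mM | run made earlier |  |
| flask | 44 mM | 52.8 mM |  | 30 h |

| run | time / h | complex with two exchanged / % | starting complex / % |
|---|---|---|---|
| epsilon | 2.50 | 23.3 | 8.4 |
| epsilon | 4.00 | 23.5 | 8.4 |
| epsilon | 6.00 | 24.0 | 8.4 |
| epsilon | 8.00 | 23.7 | 8.7 |
| epsilon | 12.0 | 23.9 | 8.6 |
| epsilon | 20.0 | 23.1 | 8.3 |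
| epsilon | 30.0 | 23.1 | 8.2 |
| delta | 1.50 | 13.6 | 0.7 |
| delta | 5.00 | 13.8 | 0.3 |
| delta | 8.00 | 13.8 | 0.2 |
| delta | 12.0 | 14.4 | 0.3 |
| delta | 20.0 | 13.5 | 0.5 |
| delta | 25.0 | 13.8 | 0 |
| delta | 30.0 | 13.4 | 0.4 |
| zeta | 2.50 | 10.9 | 38.1 |
| zeta | 5.00 | 10.3 | 38.3 |
| zeta | 8.00 | 11.3 | 37.5 |
| zeta | 15.0 | 10.7 | 37.6 |
| zeta | 30.0 | 11.4 | 37.5 |

(scatter of a reading: 0.3 percentage points)

- the reaction counts as stopped when no species that holds the starting complex changes by six tenths of a point or more over the second half of the time

* which holds at 30 h: what has brought the reaction to rest, or that it has not come to rest (forward and back rates have come level / it is still moving / the incoming ligand has run out first / all of the starting complex has reacted)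
* complex with two exchanged at 30 h, in percent of the starting complex charged

The leftover starting complex was what I planned the next run on. It stood flat from the first reading in zeta and epsilon, so I kept 30 h and set the flask at 52.8 mM of incoming ligand, which puts c(incoming ligand)/c(starting complex) between those two runs. I assumed that every incoming ligand had reacted, making it the limiting reagent, and followed one molecule of it. Its first-hit share is the reacted starting complex divided by that ratio. The later share is the complex with two exchanged per ligand that went beyond a first hit.

| run | ligand per complex | starting complex left | first-hit share | later share |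
|---|---|---|---|---|
| zeta | 0.800 | 37.8% | 0.778 | 0.613 |
| epsilon | 1.68 | 8.43% | 0.544 | 0.307 |

A straight line between these rows, at the flask's ratio of 1.20, gave a first-hit share of 0.672 and a later share of 0.474. So I expected 19.4% of the starting complex left and 18.7% of complex with two exchanged, and the leftover was the reading to watch.

The forecast gave 18.5% and "the incoming ligand has run out first": “So the stop is ligand exhaustion, not equilibrium”.

The flask gave "the incoming ligand has run out first", with 18.6% of complex with two exchanged, 20% of starting complex and 0% of incoming ligand left.

    complex with three exchanged + incoming ligand → leaving ligand + complex with four exchanged (k = 0.0420 M⁻¹ s⁻¹)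
    complex with one exchanged + incoming ligand → leaving ligand + complex with two exchanged (k = 0.0860 M⁻¹ s⁻¹)
    complex with two exchanged + incoming ligand → over-reaction product (k = 0.0760 M⁻¹ s⁻¹)
    starting complex + incoming ligand → leaving ligand + complex with one exchanged (k = 0.180 M⁻¹ s⁻¹)
    complex with two exchanged + incoming ligand → leaving ligand + complex with three exchanged (k = 0.0640 M⁻¹ s⁻¹)

The rate constant for starting complex taking incoming ligand, 0.18 M⁻¹ s⁻¹, was larger than the one for complex with one exchanged, 0.086 M⁻¹ s⁻¹, which was about half of it. The flask's first-hit share, reckoned from its result, was 0.667, against my 0.672. For the neighbour flask with 32 mM of incoming ligand, the line carried below zeta gives a share of 0.797, so 42.1% of starting complex left; that flask holds 42%.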